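**Retrosynthetic overview**
1. Feature: numbering C1 (quaternary carbinol bearing C7H2OBz), C2 (CHOH), C3/C4 (CH2), C5 (CHOBz), C6 (CHOH), the only ring, carbocycle C1–C6, is the ring of bromobenzene. C6 and C5 are its ortho and meta carbons, and the bromine on C1 marks the place of C7. The ring is present from the start; no ring is formed later.
2. C5–OBz ⇒ SN2 inversion by benzoate on the O5/O6 cyclic sulfate of a cis-diol (C5 reacts because C6 adjoins quaternary C1); O7–Bz ⇒ acylation.
3. C1–O (β) / C2–O (α) ⇒ epoxide anti to the O5/O6 acetonide, opened by hydroxide at C2.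
4. C1–C7 ⇒ Stille hydroxymethylation of the vinyl bromide; C3–C4 ⇒ diimide reduction.
5. C5–O and C6–O (cis, both stereocentres) ⇒ toluene dioxygenase cis-dihydroxylation of bromobenzene.

Key step: step 1

Convention and assumption: atoms are numbered C1–C7 as above throughout; α is the ring face carrying O6 (the face of the two enzyme-delivered oxygens), β the opposite face. The oxidation is assumed to be run with a recombinant E. coli host that expresses toluene dioxygenase and lacks the cis-diol dehydrogenase.

Step 1
Reactants: 1 bromobenzene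
Product: 2 (1S,2S)-3-bromocyclohexa-3,5-diene-1,2-diol
Conditions: E. coli JM109 (pDTG601), IPTG-induced, glucose-fed fermentation in mineral salts medium, air, PhBr fed, pH 6.8–7.0, 35 °C; EtOAc extraction
Reagents that add atoms: dioxygen, O=O
Why: Arene cis-dihydroxylation by a Rieske non-heme iron dioxygenase: electrons from NADH pass through the reductase and the [2Fe–2S] ferredoxin to the mononuclear iron site (divalent iron in the resting state), which binds O2 and transfers both oxygen atoms suprafacially to the C5–C6 edge (meta and ortho carbons of bromobenzene), forming the C5–O and C6–O bonds in one event. The closest known reaction type is this same whole-cell toluene dioxygenase oxidation of monohalobenzenes to homochiral cis-dihydrodiols. No ring is closed; the arene carbocycle becomes the cyclohexane ring of the target. Both new stereocentres (C5 and C6, cis) are set by the chiral active-site pocket, which orients the halogen and exposes one enantioface of the ortho–meta bond, giving the (1S,2S)-diol. The step needs ortho–meta regioselectivity and survival of the diene diol: the first comes from substrate binding in the enzyme, the second from the absence of the dehydrogenase and a neutral broth that avoids acid-promoted dehydration to bromophenols.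

Step 2
Reactants: 2 (1S,2S)-3-bromocyclohexa-3,5-diene-1,2-diol
Product: 3 (1S,2S)-3-bromocyclohex-3-ene-1,2-diol
Conditions: KO2CN=NCO2K, AcOH, MeOH, 0 °C to rt
Reagents that add atoms: none
Why: Diimide reduction, in which HN=NH transfers H2 through a concerted cyclic transition state that is sensitive to substitution, so the cis-disubstituted C3=C4 alkene is saturated while the bromine-bearing C1=C2 alkene and the C–Br bond stay intact, which also removes the diene before it can undergo Diels–Alder dimerisation; no stereocentre is formed.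

Step 3
Reactants: 3 (1S,2S)-3-bromocyclohex-3-ene-1,2-diol
Product: 4 (3aS,7aS)-4-bromo-2,2-dimethyl-3a,6,7,7a-tetrahydro-1,3-benzodioxole
Conditions: Me2C(OMe)2, p-TsOH·H2O (cat.), acetone, rt
Reagents that add atoms: 2,2-dimethoxypropane, COC(C)(C)OC
Why: Acid-catalysed transketalisation (acetonide formation), in which the cis-1,2-diol closes a five-membered dioxolane that masks O5 and O6 together and creates the facial bias used in step 6, with the stereocentres untouched.

Step 4
Reactants: 4 (3aS,7aS)-4-bromo-2,2-dimethyl-3a,6,7,7a-tetrahydro-1,3-benzodioxole; 5 (tributylstannyl)methanol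
Product: 6 [(3aR,7aS)-2,2-dimethyl-3a,6,7,7a-tetrahydro-1,3-benzodioxol-4-yl]methanol
Conditions: Pd(PPh3)4 (cat.), 1,4-dioxane, 100 °C
Reagents that add atoms: (tributylstannyl)methanol 5, OC[Sn](CCCC)(CCCC)CCCC
Why: Stille cross-coupling (hydroxymethylation), in which oxidative addition of the vinyl bromide to zerovalent palladium, transfer of the α-oxygenated hydroxymethyl group from tin in preference to butyl, and reductive elimination form the C1–C7 bond without moving the alkene; no stereocentre is created.

Step 5
Reactants: 6 [(3aR,7aS)-2,2-dimethyl-3a,6,7,7a-tetrahydro-1,3-benzodioxol-4-yl]methanol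
Product: 7 (3aR,7aS)-4-{[(4-methoxybenzyl)oxy]methyl}-2,2-dimethyl-3a,6,7,7a-tetrahydro-1,3-benzodioxole
Conditions: NaH, PMBCl, Bu4NI (cat.), THF/DMF, 0 °C to rt
Reagents that add atoms: 4-methoxybenzyl chloride, COc1ccc(CCl)cc1
Why: Williamson ether synthesis on the primary allylic alkoxide, giving an O7 ether that withstands peracid and hot hydroxide, blocks Payne rearrangement of the later epoxy alcohol, and can be removed oxidatively in the presence of benzyl ethers.

Step 6
Reactants: 7 (3aR,7aS)-4-{[(4-methoxybenzyl)oxy]methyl}-2,2-dimethyl-3a,6,7,7a-tetrahydro-1,3-benzodioxole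
Product: 8 1,2-β-epoxide of 7 (epoxide oxygen bridging C1 and C2 on the β face, anti to the α-acetonide on C5/C6; C1 carries CH2OPMB)
Conditions: mCPBA, NaHCO3, CH2Cl2, 0 °C to rt
Reagents that add atoms: 3-chloroperoxybenzoic acid, OOC(=O)c1cccc(Cl)c1
Why: Prilezhaev epoxidation of the electron-rich trisubstituted alkene from the β face, because the cis-fused acetonide (allylic O6 on the α face) shields the α face and the O7 ether offers no hydrogen-bond direction, which sets C1 (C–O β, final configuration) and C2 (C–O β, to be inverted).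

Step 7
Reactants: 8 1,2-β-epoxide of 7
Product: 9 (3aS,4S,5R,7aS)-4-{[(4-methoxybenzyl)oxy]methyl}-2,2-dimethylhexahydro-1,3-benzodioxole-4,5-diol (C1–OH β, C2–OH α)
Conditions: KOH, DMSO/H2O (4:1), 100 °C
Reagents that add atoms: water, O (delivered as hydroxide from KOH, [K+].[OH-])
Why: Base-mediated SN2 epoxide hydrolysis, in which hydroxide cannot attack the fully substituted C1 and therefore opens the epoxide at secondary C2 from the α face with inversion (trans-diaxial opening in the sense of the Fürst–Plattner rule), giving C2–OH α and leaving the C1–O bond β, while the O7 ether excludes a Payne rearrangement that would deliver the opposite C1/C2 configuration.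

Step 8
Reactants: 9 (3aS,4S,5R,7aS)-4-{[(4-methoxybenzyl)oxy]methyl}-2,2-dimethylhexahydro-1,3-benzodioxole-4,5-diol
Product: 10 (3aS,4S,5R,7aS)-4,5-bis(benzyloxy)-4-{[(4-methoxybenzyl)oxy]methyl}-2,2-dimethylhexahydro-1,3-benzodioxole
Conditions: NaH (excess), BnBr, Bu4NI (cat.), DMF, 0 to 40 °C
Reagents that add atoms: benzyl bromide, BrCc1ccccc1
Why: Williamson ether synthesis on both the secondary C2 and the tertiary C1 alkoxide, so that only O5/O6 can react at the cyclic sulfate stage and the tertiary oxygen cannot later displace an activated C6–O bond; no stereocentre is affected.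

Step 9
Reactants: 10 (3aS,4S,5R,7aS)-4,5-bis(benzyloxy)-4-{[(4-methoxybenzyl)oxy]methyl}-2,2-dimethylhexahydro-1,3-benzodioxole
Product: 11 [(3aS,4S,5R,7aS)-4,5-bis(benzyloxy)-2,2-dimethylhexahydro-1,3-benzodioxol-4-yl]methanol
Conditions: DDQ, CH2Cl2/pH 7 phosphate buffer (10:1), 0 °C to rt
Reagents that add atoms: none
Why: Oxidative PMB ether cleavage, in which DDQ abstracts hydride from the electron-rich 4-methoxybenzyl position and water hydrolyses the resulting oxocarbenium ion, releasing O7–H while the less electron-rich benzyl ethers and the acetonide remain.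

Step 10
Reactants: 11 [(3aS,4S,5R,7aS)-4,5-bis(benzyloxy)-2,2-dimethylhexahydro-1,3-benzodioxol-4-yl]methanol; 12 benzoyl chloride
Product: 13 [(3aS,4S,5R,7aS)-4,5-bis(benzyloxy)-2,2-dimethylhexahydro-1,3-benzodioxol-4-yl]methyl benzoate
Conditions: BzCl, pyridine, DMAP (cat.), CH2Cl2, 0 °C to rt
Reagents that add atoms: benzoyl chloride 12, O=C(Cl)c1ccccc1
Why: DMAP-catalysed acylation of the only free hydroxyl, primary O7–H, which installs the C7 benzoate of the target with no selectivity problem.

Step 11
Reactants: 13 [(3aS,4S,5R,7aS)-4,5-bis(benzyloxy)-2,2-dimethylhexahydro-1,3-benzodioxol-4-yl]methyl benzoate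
Product: 14 [(1R,2S,3S,6R)-1,6-bis(benzyloxy)-2,3-dihydroxycyclohexyl]methyl benzoate (C5–OH and C6–OH both α)
Conditions: AcOH/H2O (4:1), 45 °C
Reagents that add atoms: none
Why: Acid-catalysed acetal hydrolysis of the dioxolane to the cis C5/C6 diol under conditions in which benzyl ethers and the benzoate are stable and acyl migration is slow.

Step 12
Reactants: 14 [(1R,2S,3S,6R)-1,6-bis(benzyloxy)-2,3-dihydroxycyclohexyl]methyl benzoate
Product: 16 O5/O6 cyclic sulfate of 14, via cyclic sulfite 15 (not isolated)
Conditions: SOCl2, Et3N, CH2Cl2, 0 °C; then RuCl3·xH2O (cat.), NaIO4, MeCN/H2O, 0 °C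
Reagents that add atoms: thionyl chloride, O=S(Cl)Cl; sodium periodate, [Na+].[O-]I(=O)(=O)=O
Why: Cyclic sulfate formation (cyclic sulfite, then S-oxidation by catalytic RuO4 regenerated with NaIO4), in which the cis diol closes the five-membered ring and a short cold oxidation that spares the benzyl ethers turns both C–O bonds into leaving groups without touching the stereocentres.

Step 13
Reactants: 16 O5/O6 cyclic sulfate of 14; 17 benzoic acid
Product: 19 [(1R,2S,3R,6R)-3-(benzoyloxy)-1,6-bis(benzyloxy)-2-hydroxycyclohexyl]methyl benzoate, via cesium C6-sulfate monoester 18 (not isolated)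
Conditions: PhCO2H (2 equiv), Cs2CO3 (1 equiv), DMF, 60 °C; then H2SO4 (cat.), H2O (2 equiv), THF, rt
Reagents that add atoms: benzoic acid 17, O=C(O)c1ccccc1
Why: Nucleophilic opening of a cyclic sulfate followed by acid hydrolysis of the sulfate monoester, in which benzoate attacks C5 by SN2 from the β face with inversion because C6 is flanked by the fully substituted, oxygen-bearing C1 (neopentyl-type hindrance plus inductive deactivation), which sets the C5 benzoate β and trans to O6, and catalytic acid then cleaves the S–O bond of the C6 sulfate with retention.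

Step 14
Reactants: 19 [(1R,2S,3R,6R)-3-(benzoyloxy)-1,6-bis(benzyloxy)-2-hydroxycyclohexyl]methyl benzoate
Product: 20 [(1S,2S,3R,6R)-3-(benzoyloxy)-1,2,6-trihydroxycyclohexyl]methyl benzoate
Conditions: H2 (1 atm), Pd(OH)2/C, EtOAc, rt
Reagents that add atoms: none
Why: Hydrogenolysis of the two benzylic C–O bonds under neutral conditions, which leaves both benzoates in place, avoids base-promoted acyl migration and unveils the C1 and C2 hydroxyls of the target.

**Compound list**
1 | bromobenzene | Brc1ccccc1 | starting material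
2 | (1S,2S)-3-bromocyclohexa-3,5-diene-1,2-diol | BrC1=CC=C[C@H](O)[C@@H]1O | intermediate
3 | (1S,2S)-3-bromocyclohex-3-ene-1,2-diol | BrC1=CCC[C@H](O)[C@@H]1O | intermediate
4 | (3aS,7aS)-4-bromo-2,2-dimethyl-3a,6,7,7a-tetrahydro-1,3-benzodioxole | BrC1=CCC[C@@H]2OC(C)(C)O[C@H]12 | intermediate
5 | (tributylstannyl)methanol | CCCC[Sn](CCCC)(CCCC)CO | starting material
6 | [(3aR,7aS)-2,2-dimethyl-3a,6,7,7a-tetrahydro-1,3-benzodioxol-4-yl]methanol | OCC1=CCC[C@@H]2OC(C)(C)O[C@H]12 | intermediate
7 | (3aR,7aS)-4-{[(4-methoxybenzyl)oxy]methyl}-2,2-dimethyl-3a,6,7,7a-tetrahydro-1,3-benzodioxole | COc1ccc(COCC2=CCC[C@@H]3OC(C)(C)O[C@H]23)cc1 | intermediate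
8 | 1,2-β-epoxide of 7 (epoxide O on C1/C2 anti to the C5/C6 acetonide) | COc1ccc(COC[C@]23O[C@H]2CC[C@@H]4OC(C)(C)O[C@H]34)cc1 | intermediate
9 | (3aS,4S,5R,7aS)-4-{[(4-methoxybenzyl)oxy]methyl}-2,2-dimethylhexahydro-1,3-benzodioxole-4,5-diol | COc1ccc(COC[C@]2(O)[C@H](O)CC[C@@H]3OC(C)(C)O[C@H]23)cc1 | intermediate
10 | (3aS,4S,5R,7aS)-4,5-bis(benzyloxy)-4-{[(4-methoxybenzyl)oxy]methyl}-2,2-dimethylhexahydro-1,3-benzodioxole | COc1ccc(COC[C@]2(OCc4ccccc4)[C@H](OCc5ccccc5)CC[C@@H]3OC(C)(C)O[C@H]23)cc1 | intermediate
11 | [(3aS,4S,5R,7aS)-4,5-bis(benzyloxy)-2,2-dimethylhexahydro-1,3-benzodioxol-4-yl]methanol | OC[C@]1(OCc2ccccc2)[C@H](OCc2ccccc2)CC[C@@H]2OC(C)(C)O[C@H]12 | intermediate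
12 | benzoyl chloride | O=C(Cl)c1ccccc1 | starting material
13 | [(3aS,4S,5R,7aS)-4,5-bis(benzyloxy)-2,2-dimethylhexahydro-1,3-benzodioxol-4-yl]methyl benzoate | O=C(OC[C@]1(OCc2ccccc2)[C@H](OCc2ccccc2)CC[C@@H]2OC(C)(C)O[C@H]12)c1ccccc1 | intermediate
14 | [(1R,2S,3S,6R)-1,6-bis(benzyloxy)-2,3-dihydroxycyclohexyl]methyl benzoate | O=C(OC[C@]1(OCc2ccccc2)[C@H](OCc2ccccc2)CC[C@H](O)[C@@H]1O)c1ccccc1 | intermediate
15 | O5/O6 cyclic sulfite of 14 (mixture of sulfur epimers) | O=C(OC[C@]1(OCc2ccccc2)[C@H](OCc2ccccc2)CC[C@@H]2OS(=O)O[C@H]12)c1ccccc1 | intermediate (not isolated)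
16 | O5/O6 cyclic sulfate of 14 | O=C(OC[C@]1(OCc2ccccc2)[C@H](OCc2ccccc2)CC[C@@H]2OS(=O)(=O)O[C@H]12)c1ccccc1 | intermediate
17 | benzoic acid | O=C(O)c1ccccc1 | starting material
18 | cesium salt of the C6 sulfate monoester of 19 (C5–OBz β, C6–OSO3 α) | O=C(OC[C@]1(OCc2ccccc2)[C@H](OCc2ccccc2)CC[C@@H](OC(=O)c2ccccc2)[C@@H]1OS(=O)(=O)[O-])c1ccccc1.[Cs+] | intermediate (not isolated)
19 | [(1R,2S,3R,6R)-3-(benzoyloxy)-1,6-bis(benzyloxy)-2-hydroxycyclohexyl]methyl benzoate | O=C(OC[C@]1(OCc2ccccc2)[C@H](OCc2ccccc2)CC[C@@H](OC(=O)c2ccccc2)[C@@H]1O)c1ccccc1 | intermediate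
20 | [(1S,2S,3R,6R)-3-(benzoyloxy)-1,2,6-trihydroxycyclohexyl]methyl benzoate | O=C(OC[C@]1(O)[C@H](O)CC[C@@H](OC(=O)c2ccccc2)[C@@H]1O)c1ccccc1 | target

**Step count**
Total steps: 14. Longest linear sequence: 14 steps, from bromobenzene 1 to target 20.

**Steps most likely to fail**

Step 7 (hydroxide opening of epoxide 8). The SN2 attack at a secondary carbon next to a quaternary centre may be sluggish, and hot base may instead isomerise the epoxide to an allylic alcohol by proton abstraction. Fallback, setting out from alkene 7 and returning at diol 9: dihydroxylation with OsO4 (cat.) and N-methylmorpholine N-oxide in acetone/H2O should occur on the β face, anti to the acetonide as in step 6, and give the cis-diol with C1–OH and C2–OH both β, F2. Parikh–Doering oxidation (SO3·pyridine, DMSO, i-Pr2NEt) of its only oxidisable hydroxyl would give the C2 ketone with the C1 hydroxyl retained, F3. Hydroxyl-directed reduction with Me4NBH(OAc)3 (MeCN/AcOH, −20 °C), in which boron bound to O1 delivers hydride to the β face of C2 (also the face remote from C7 and the acetonide), would then place the C2 hydroxyl α and give trans-diol 9.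

Step 13 (benzoate opening of cyclic sulfate 16). Elimination across C4–C5 or C5–C6 may compete with substitution, regioselectivity between C5 and C6 may erode, and hydrolysis of the sulfate monoester may be incomplete. Fallback, setting out from diol 14 (bypassing the cyclic sulfate) and returning at 19: a Mitsunobu reaction (PPh3, diisopropyl azodicarboxylate, benzoic acid 17, THF, 0 °C to rt) should esterify the less hindered C5 hydroxyl with inversion and give 19 directly; no new compound arises (F0).

Step 4 (Stille hydroxymethylation). Transfer of the sp3 hydroxymethyl group from tin may be slow, allowing butyl transfer and protodebromination to compete. Fallback, setting out from vinyl bromide 4 and returning at allylic alcohol 6: palladium-catalysed methoxycarbonylation (Pd(OAc)2, 1,3-bis(diphenylphosphino)propane, CO 1 atm, MeOH, Et3N, DMF, 70 °C) would give methyl (3aR,7aS)-2,2-dimethyl-3a,6,7,7a-tetrahydro-1,3-benzodioxole-4-carboxylate F1, and 1,2-reduction of this enoate with i-Bu2AlH (CH2Cl2, −78 °C) would give 6.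

**Further compounds**
F1 | step 4 | methyl (3aR,7aS)-2,2-dimethyl-3a,6,7,7a-tetrahydro-1,3-benzodioxole-4-carboxylate | COC(=O)C1=CCC[C@@H]2OC(C)(C)O[C@H]12
F2 | step 7 | C2 epimer of diol 9 (cis-diol, C1–OH and C2–OH both β; O7-PMB, O5/O6 acetonide) | COc1ccc(COC[C@]2(O)[C@@H](O)CC[C@@H]3OC(C)(C)O[C@H]23)cc1
F3 | step 7 | C2 ketone of F2 (C1–OH β retained; O7-PMB, O5/O6 acetonide) | COc1ccc(COC[C@]2(O)C(=O)CC[C@@H]3OC(C)(C)O[C@H]23)cc1
F0 | step 13 | none | none
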